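**Plan**

Guaiane numbering is used throughout and kept for the decalin precursors: small ring C1–C5 (C4 methyl), large ring C1, C5–C10 (C7 isopropyl, C8 oxygen, C10 methyl).

1. Retrosynthesis: cut the C8–O vanillate ester; trace C5–H and C3=C4 back to a C3 carbinol with a C4=C5 alkene (reductive 1,3-transposition), and C1=C10 back to a C10 acetate.
2. Then cut C1–C5 and restore C5–C10: the 5/7 skeleton becomes a 6/6 eudesma-1,4-dien-3-one, which Robinson annulation (C1–C10 and C4=C5 bonds) cuts to a 4-hydroxy-5-isopropyl-2-methylcyclohexanone derived from (R)-carvone.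
3. Enabling feature: C1–C5 of the cyclopentene plus the trigonal C10 are exactly the six atoms of a cross-conjugated cyclohexadienone (ring A). Its β,β′ carbons C1 and C5 flank the quaternary C10 and can bond to each other; the C4 methyl steers the subsequent opening to the 5/7 skeleton.
4. Forward order: ring B from carvone is oxygenated at C8; ring A is annulated and dehydrogenated; light contracts ring A to a cyclopentenone while ring B grows to seven atoms; then elimination, esterification, ketone reduction, transposition and phenol release.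
5. Stereochemistry: C7 from (R)-carvone; C8 by oxidation anti to the isopropyl group; C10 needs no control (both epimers converge once C10 is trigonal); C5 from a reagent-controlled reduction at C3, relayed by Mitsunobu inversion and suprafacial diazene hydrogen transfer.

Key step: step 7

Remark: compounds 8 to 12 are drawn as the C10 epimer expected to predominate from axial Michael addition (methyl trans to isopropyl); the other epimer is carried along because C1 and C10 become trigonal in step 8.

**Route**

Step 1
Reactants: 1 (R)-(−)-carvone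
Product: 2 (5R)-5-isopropyl-2-methylcyclohex-2-en-1-one (carvotanacetone)
Conditions: H2 (1 atm), RhCl(PPh3)3 (cat.), benzene, 25 °C
Reagents that add atoms: none
Why: Homogeneous hydrogenation with RhCl(PPh3)3 should reduce only the unhindered 1,1-disubstituted isopropenyl alkene and leave the conjugated trisubstituted enone and the existing stereocentre untouched.

Step 2
Reactants: 2 carvotanacetone
Product: 3 (R)-[(5-isopropyl-2-methylcyclohexa-1,3-dien-1-yl)oxy]trimethylsilane
Conditions: MeMgBr, FeCl3 (cat.), Et2O, −20 °C; then Me3SiCl, Et3N, DMPU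
Reagents that add atoms: chlorotrimethylsilane, C[Si](C)(C)Cl
Why: The iron-modified Grignard base should remove the γ proton at ring C4 instead of adding to the carbonyl or enolising toward C6, and O-silylation of the linear magnesium dienolate gives the through-conjugated silyl dienol ether (kinetic γ-deprotonation of an enone).

Step 3
Reactants: 3 silyl dienol ether
Product: 5 (4R,5R)-4-hydroxy-5-isopropyl-2-methylcyclohex-2-en-1-one, via epoxy silyl dienol ether 4 (not isolated)
Conditions: mCPBA, NaHCO3, CH2Cl2, −20 °C; then Et3N·3HF, THF, 0 °C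
Reagents that add atoms: 3-chloroperbenzoic acid, OOC(=O)c1cccc(Cl)c1
Why: Vinylogous Rubottom oxidation, as in the 6-hydroxylation of steroidal 3,5-dienol ethers: the peracid should epoxidise the distal, less hindered alkene on the face anti to the adjacent isopropyl group, and fluoride-induced collapse of the epoxide gives the γ-hydroxy enone with the new hydroxyl trans to isopropyl; strong acid is avoided because the product can dehydrate to a phenol.

Step 4
Reactants: 5 γ-hydroxy enone
Product: 6 (2R,4S,5R)-4-hydroxy-5-isopropyl-2-methylcyclohexan-1-one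
Conditions: H2 (1 atm), Pd/C (10% Pd on carbon), EtOAc, 25 °C
Reagents that add atoms: none
Why: Heterogeneous hydrogenation of the conjugated alkene should give the saturated ketone; the C2 methyl centre is epimerisable (the all-equatorial isomer is drawn) and its configuration does not matter because this carbon is re-enolised in step 5.

Step 5
Reactants: 6 hydroxy ketone; 7 ethyl vinyl ketone
Product: 9 (4aS,6S,7R)-6-hydroxy-7-isopropyl-1,4a-dimethyl-4,4a,5,6,7,8-hexahydronaphthalen-2(3H)-one, via Michael adduct diketone 8 (not isolated)
Conditions: KOH, EtOH, −10 to 25 °C; then KOH, EtOH, reflux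
Reagents that add atoms: none
Why: Robinson annulation: the more substituted (thermodynamic) enolate adds to the enone at the methyl-bearing carbon to create quaternary C10 (axial attack on the chair with equatorial isopropyl and hydroxyl puts the methyl trans to isopropyl, and either epimer serves), and intramolecular aldol condensation closes ring A as the 4-methyl enone.

Step 6
Reactants: 9 octalone
Product: 10 (4aR,6S,7R)-6-hydroxy-7-isopropyl-1,4a-dimethyl-5,6,7,8-tetrahydronaphthalen-2(4aH)-one
Conditions: DDQ, dioxane, reflux
Reagents that add atoms: none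
Why: Quinone dehydrogenation of a 4-en-3-one under neutral conditions should remove hydrogen from C1 and C2 through the cross-conjugated enol and give the 1,4-dien-3-one, as is standard for 4-methyl octalones and steroidal enones; the saturated secondary alcohol is not oxidised.

Step 7
Reactants: 10 cross-conjugated dienone
Product: 12 (5R,6S,8S,8aS)-6-hydroxy-5-isopropyl-3,8-dimethyl-2-oxo-1,2,4,5,6,7,8,8a-octahydroazulen-8-yl acetate, via cyclopropyl oxyallyl zwitterion 11 (not isolated)
Conditions: hν (medium-pressure Hg lamp, Pyrex filter), anhydrous AcOH, N2, 20 °C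
Reagents that add atoms: acetic acid, CC(=O)O
Why: Excitation of the dienone and β,β′-bonding between C1 and C5 gives zwitterion 11; O-protonation by acetic acid makes it a cyclopropylcarbinyl (2-hydroxyallyl) cation whose C5–C10 bond cleaves as acetate adds to C10, so C10 leaves ring A (six to five atoms) and ring B grows from six to seven. The closest known reaction type is the photorearrangement of α-santonin and other 4-methylcyclohexa-2,5-dienones to 5/7-fused hydroxy or acetoxy enones in acidic media. The five-membered ring is closed by the photochemical C1–C5 bonding (formally a disrotatory closure across the C1–C5 termini of the dienone, giving a bicyclo[3.1.0] unit), while the seven-membered ring is not closed by bond formation but results from fragmentation of the shared cyclopropane bond. The new centres C1 (H) and C10 (OAc) are set stereospecifically by the configuration of C10 in 10 (bonding on one face, acetate entering anti to the departing C5), and because both become trigonal in step 8 either C10 epimer of 10 is funnelled to the same dienone. The step needs opening of the C5–C10 and not the C1–C10 cyclopropane bond (which would give a spiro ketone) and protonation faster than the sigmatropic shift to a lumiketone; the C4 methyl, which stabilises positive charge at C4, and the acidic solvent should secure both.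

Step 8
Reactants: 12 acetoxy enone
Product: 13 (5R,6S)-6-hydroxy-5-isopropyl-3,8-dimethyl-4,5,6,7-tetrahydroazulen-2(1H)-one
Conditions: DBU, toluene, 25 to 60 °C
Reagents that add atoms: none
Why: Vinylogous E1cB elimination: only the C1 proton is acidified (γ to the carbonyl through C4=C5), so its removal and loss of the tertiary C10 acetate should give the through-conjugated C1=C10 dienone regiospecifically, erasing the C1 and C10 stereocentres.

Step 9
Reactants: 13 hydroxy dienone; 14 4-acetoxy-3-methoxybenzoic acid
Product: 15 (5R,6S)-5-isopropyl-3,8-dimethyl-2-oxo-1,2,4,5,6,7-hexahydroazulen-6-yl 4-acetoxy-3-methoxybenzoate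
Conditions: DCC, 4-(dimethylamino)pyridine (cat.), CH2Cl2, 0 to 25 °C
Reagents that add atoms: none
Why: Steglich esterification should acylate the only hydroxyl with retention at C8; the phenol is masked as its acetate so that it cannot be acylated itself.

Step 10
Reactants: 15 keto ester
Product: 16 (2R,5R,6S)-2-hydroxy-5-isopropyl-3,8-dimethyl-1,2,4,5,6,7-hexahydroazulen-6-yl 4-acetoxy-3-methoxybenzoate
Conditions: (S)-1-methyl-3,3-diphenyltetrahydro-1H,3H-pyrrolo[1,2-c][1,3,2]oxazaborole (20 mol%), catecholborane, toluene, −78 to −40 °C; aq. NaOH work-up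
Reagents that add atoms: none
Why: Corey–Bakshi–Shibata reduction: the oxazaborolidine–borane complex distinguishes the α-methyl alkenyl flank (large) from the CH2 flank (small) of the ketone, so the (S)-catalyst should deliver hydride to give the (2R) carbinol under reagent control; catecholborane at low temperature spares both esters and the alkenes.

Step 11
Reactants: 16 allylic alcohol
Product: 19 (3aR,5R,6S)-5-isopropyl-3,8-dimethyl-1,3a,4,5,6,7-hexahydroazulen-6-yl 4-acetoxy-3-methoxybenzoate, via allylic sulfonylhydrazine 17 (not isolated), via allylic diazene 18 (not isolated)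
Conditions: 2-nitrobenzenesulfonylhydrazide, PPh3, diethyl azodicarboxylate, THF, −30 °C, then 23 °C
Reagents that add atoms: none
Why: Mitsunobu displacement of the allylic carbinol by the sulfonylhydrazide occurs with inversion at C3; on warming the adduct loses sulfinic acid, and the allylic diazene undergoes a retro-ene reaction that delivers hydrogen to C5 on the face of the former C–N bond, moves the alkene to C3=C4 and expels N2 (reductive 1,3-transposition of an allylic alcohol), so the (R) carbinol should be relayed to (R)-C5 while C1=C10 stays in place.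

Step 12
Reactants: 19 O-acetyl ester
Product: 20 (3aR,5R,6S)-5-isopropyl-3,8-dimethyl-1,3a,4,5,6,7-hexahydroazulen-6-yl 4-hydroxy-3-methoxybenzoate
Conditions: K2CO3, MeOH, 0 °C
Reagents that add atoms: none
Why: Base-catalysed methanolysis cleaves the activated aryl acetate much faster than the hindered secondary alkyl benzoate, and no stereocentre or alkene is base-labile under these conditions.

**Compound list**

1 | (R)-(−)-carvone, (5R)-2-methyl-5-(prop-1-en-2-yl)cyclohex-2-en-1-one | CC1=CC[C@H](CC1=O)C(C)=C | starting material
2 | (5R)-5-isopropyl-2-methylcyclohex-2-en-1-one | CC1=CC[C@H](CC1=O)C(C)C | intermediate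
3 | (R)-[(5-isopropyl-2-methylcyclohexa-1,3-dien-1-yl)oxy]trimethylsilane | CC1=C(O[Si](C)(C)C)C[C@H](C(C)C)C=C1 | intermediate
4 | trimethyl{[(1S,5R,6R)-5-isopropyl-2-methyl-7-oxabicyclo[4.1.0]hept-2-en-3-yl]oxy}silane, oxirane anti to isopropyl | CC1=C(O[Si](C)(C)C)C[C@H](C(C)C)[C@H]2O[C@@H]12 | intermediate
5 | (4R,5R)-4-hydroxy-5-isopropyl-2-methylcyclohex-2-en-1-one | O[C@H]1C=C(C)C(=O)C[C@@H]1C(C)C | intermediate
6 | (2R,4S,5R)-4-hydroxy-5-isopropyl-2-methylcyclohexan-1-one | O[C@H]1C[C@@H](C)C(=O)C[C@@H]1C(C)C | intermediate
7 | ethyl vinyl ketone, pent-1-en-3-one | CCC(=O)C=C | starting material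
8 | (2S,4S,5R)-4-hydroxy-5-isopropyl-2-methyl-2-(3-oxopentyl)cyclohexan-1-one | O[C@H]1C[C@](C)(CCC(=O)CC)C(=O)C[C@@H]1C(C)C | intermediate
9 | (4aS,6S,7R)-6-hydroxy-7-isopropyl-1,4a-dimethyl-4,4a,5,6,7,8-hexahydronaphthalen-2(3H)-one | O[C@H]1C[C@]2(C)CCC(=O)C(C)=C2C[C@@H]1C(C)C | intermediate
10 | (4aR,6S,7R)-6-hydroxy-7-isopropyl-1,4a-dimethyl-5,6,7,8-tetrahydronaphthalen-2(4aH)-one | O[C@H]1C[C@]2(C)C=CC(=O)C(C)=C2C[C@@H]1C(C)C | intermediate
11 | C1–C5 bonded cyclopropyl oxyallyl zwitterion (enolate at C3, tertiary cation at C4, cyclopropane C1–C5–C10) | O[C@H]1C[C@]2(C)[C@H]3C=C([O-])[C+](C)[C@@]23C[C@@H]1C(C)C | intermediate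
12 | (5R,6S,8S,8aS)-6-hydroxy-5-isopropyl-3,8-dimethyl-2-oxo-1,2,4,5,6,7,8,8a-octahydroazulen-8-yl acetate | O[C@H]1C[C@](C)(OC(C)=O)[C@H]2CC(=O)C(C)=C2C[C@@H]1C(C)C | intermediate
13 | (5R,6S)-6-hydroxy-5-isopropyl-3,8-dimethyl-4,5,6,7-tetrahydroazulen-2(1H)-one | O[C@H]1CC(C)=C2CC(=O)C(C)=C2C[C@@H]1C(C)C | intermediate
14 | 4-acetoxy-3-methoxybenzoic acid | COc1cc(C(=O)O)ccc1OC(C)=O | starting material
15 | (5R,6S)-5-isopropyl-3,8-dimethyl-2-oxo-1,2,4,5,6,7-hexahydroazulen-6-yl 4-acetoxy-3-methoxybenzoate | COc1cc(C(=O)O[C@H]2CC(C)=C3CC(=O)C(C)=C3C[C@@H]2C(C)C)ccc1OC(C)=O | intermediate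
16 | (2R,5R,6S)-2-hydroxy-5-isopropyl-3,8-dimethyl-1,2,4,5,6,7-hexahydroazulen-6-yl 4-acetoxy-3-methoxybenzoate | COc1cc(C(=O)O[C@H]2CC(C)=C3C[C@@H](O)C(C)=C3C[C@@H]2C(C)C)ccc1OC(C)=O | intermediate
17 | (2S,5R,6S)-5-isopropyl-3,8-dimethyl-2-[1-(2-nitrophenylsulfonyl)hydrazin-1-yl]-1,2,4,5,6,7-hexahydroazulen-6-yl 4-acetoxy-3-methoxybenzoate | COc1cc(C(=O)O[C@H]2CC(C)=C3C[C@H](N(N)S(=O)(=O)c4ccccc4[N+](=O)[O-])C(C)=C3C[C@@H]2C(C)C)ccc1OC(C)=O | intermediate
18 | (2S,5R,6S)-2-diazenyl-5-isopropyl-3,8-dimethyl-1,2,4,5,6,7-hexahydroazulen-6-yl 4-acetoxy-3-methoxybenzoate | COc1cc(C(=O)O[C@H]2CC(C)=C3C[C@H](N=N)C(C)=C3C[C@@H]2C(C)C)ccc1OC(C)=O | intermediate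
19 | (3aR,5R,6S)-5-isopropyl-3,8-dimethyl-1,3a,4,5,6,7-hexahydroazulen-6-yl 4-acetoxy-3-methoxybenzoate | COc1cc(C(=O)O[C@H]2CC(C)=C3CC=C(C)[C@H]3C[C@@H]2C(C)C)ccc1OC(C)=O | intermediate
20 | (3aR,5R,6S)-5-isopropyl-3,8-dimethyl-1,3a,4,5,6,7-hexahydroazulen-6-yl 4-hydroxy-3-methoxybenzoate | COc1cc(C(=O)O[C@H]2CC(C)=C3CC=C(C)[C@H]3C[C@@H]2C(C)C)ccc1O | target

**Step count and risks**

Total step count: 12. Longest linear sequence: 12 steps, from (R)-carvone 1 to 20. The photochemical key step has close precedent on 4-methyl dienones and is ranked below the three steps that follow.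

Step 11 is the most likely to fail. The activated dienylic carbinol may ionise instead of being displaced, leading to elimination toward a fulvene-type triene or to attack at the far end of the diene, and this would erode both regiochemistry and the transfer of configuration to C5. The fallback sets out from ketone 15, replaces steps 10 and 11, and comes back at 19. Ketone 15 is condensed with p-toluenesulfonylhydrazide (EtOH, cat. AcOH) to the tosylhydrazone F1. Catecholborane in CHCl3 at 0 °C adds hydride to the C=N bond to give the allylic tosylhydrazine F2. Warming with NaOAc·3H2O makes F2 lose p-toluenesulfinic acid to form the same diazene 18, which rearranges to 19. No carbinol has to be activated, but the hydride face is then under substrate control, so C5 epimers may have to be separated.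

Step 3 is the second risk. The peracid may attack the more electron-rich, silyloxy-bearing alkene of 3 and hydroxylate the α carbon instead of the γ carbon. The fallback sets out from 2 and comes back at 5. Enone 2 is deconjugated with KOtBu in tBuOH followed by a fast quench into cold aqueous AcOH (kinetic α-protonation of the dienolate) to give the β,γ-unsaturated ketone (5R)-5-isopropyl-2-methylcyclohex-3-en-1-one F3. mCPBA with NaHCO3 epoxidises its only alkene anti to the isopropyl group to give the epoxy ketone F4. DBU opens F4 by E1cB to the γ-hydroxy enone 5.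

Step 5 is the third risk. Under hydroxide, polymerisation of the vinyl ketone, reversible oxa-Michael addition of the free hydroxyl and alkylation at the less substituted α carbon may all drain material before the quaternary centre forms. The fallback sets out from 6 and comes back at 8, which is then cyclised to 9 with NaOMe in MeOH. Ketone 6 is condensed with benzylamine (toluene, Dean–Stark) to the N-benzyl imine F5. The secondary enamine tautomer of F5 adds to 7 under neutral conditions at the more substituted carbon to give the alkylated imine F6. Aqueous AcOH hydrolyses F6 to diketone 8.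

Further compounds
F1 | step 11 | tosylhydrazone of 15 at the ring ketone | COc1cc(C(=O)O[C@H]2CC(C)=C3CC(=NNS(=O)(=O)c4ccc(C)cc4)C(C)=C3C[C@@H]2C(C)C)ccc1OC(C)=O
F2 | step 11 | (2S,5R,6S)-5-isopropyl-3,8-dimethyl-2-[2-(4-methylphenylsulfonyl)hydrazin-1-yl]-1,2,4,5,6,7-hexahydroazulen-6-yl 4-acetoxy-3-methoxybenzoate | COc1cc(C(=O)O[C@H]2CC(C)=C3C[C@H](NNS(=O)(=O)c4ccc(C)cc4)C(C)=C3C[C@@H]2C(C)C)ccc1OC(C)=O
F3 | step 3 | (5R)-5-isopropyl-2-methylcyclohex-3-en-1-one, C2 epimers | CC1C=C[C@H](CC1=O)C(C)C
F4 | step 3 | 3,4-epoxide of F3 with the oxirane anti to isopropyl | CC1[C@@H]2O[C@@H]2[C@H](CC1=O)C(C)C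
F5 | step 5 | N-benzyl imine of 6 | O[C@H]1C[C@@H](C)C(=NCc2ccccc2)C[C@@H]1C(C)C
F6 | step 5 | N-benzyl imine of diketone 8 at the ring carbonyl | O[C@H]1C[C@](C)(CCC(=O)CC)C(=NCc2ccccc2)C[C@@H]1C(C)C
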